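Numbering: tetralone C1 (C=O), C4 (stereocentre), C4a/C8a (fusion), C7/C8 (OH); ring A is the catechol ring, ring B the ketone ring; naphthalene C1' (on C4), C4' (OH), C8' (OMe).
Enabling feature: ring A has four neighbouring substituents (C4a alkyl, C8a acyl, C8–O, C7–O), and the C7 oxygen is para to C4a. This is the pattern left by an α-substituted furan that has taken up an alkyne and then opened its oxygen bridge.
Cuts: C8–OH back to C8–Br; then C4a–C8a and C7–C8 together, which opens rings A and B to a furyl bromoynone; then C1–C8a, C1–C2, C4–C4a (furan), C3=C4, and C4–C1' (a formyl carbon on the naphthalene).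
Forward: the naphthaldehyde comes from centrosymmetric 1,5-dimethoxynaphthalene; the chain grows C4 → C3/C2 → furan → C1 → C8a/C8; rings A and B close in one operation; C8–Br is exchanged for OH before debenzylation.
Stereochemistry: C4, the only stereocentre, is set as (R) by a chiral imidazolidinone when the furyl group adds to the enal. From the tetralone stage on only weak bases are used, because C4–H is then vinylogously acidic.
Key step: step 10

Assumption: the facial sense in step 5 follows the accepted shielding model for (E)-iminium ions of this imidazolidinone, by which the (2R,5R) catalyst should give (R) at C4; if the furyl group arrived on the other face, the (2S,5S) catalyst would be used.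

Step 1
Reactants: 1 1,5-dimethoxynaphthalene
Product: 3 4,8-dimethoxynaphthalene-1-carbaldehyde, via iminium salt 2 (not isolated)
Conditions: POCl3, DMF, toluene, 100 °C; then ice–H2O
Reagents that add atoms: N,N-dimethylformamide CN(C)C=O (formyl carbon); water O (formyl oxygen)
Why: Vilsmeier–Haack formylation goes para to a methoxy group, and since the two para positions of centrosymmetric 1 are equivalent only one aldehyde can form, its formyl carbon (the future C4) standing peri to the methoxy group that becomes C8'–OMe.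

Step 2
Reactants: 3 4,8-dimethoxynaphthalene-1-carbaldehyde
Product: 4 4-hydroxy-8-methoxynaphthalene-1-carbaldehyde
Conditions: NaSEt, DMF, 100 °C; then 1 M HCl
Reagents that add atoms: none
Why: Thiolate O-demethylation (SN2 at the methyl group) should pick the C4' ether because only that naphtholate is conjugated with the formyl group and is therefore the better leaving group, and the resulting anion shuts down a second cleavage.

Step 3
Reactants: 4 4-hydroxy-8-methoxynaphthalene-1-carbaldehyde
Product: 5 4-(benzyloxy)-8-methoxynaphthalene-1-carbaldehyde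
Conditions: BnBr, K2CO3, DMF, rt
Reagents that add atoms: benzyl bromide BrCc1ccccc1
Why: Williamson ether synthesis on an acidic naphthol; benzyl is inert to everything up to the last step and leaves there together with the second benzyl group.

Step 4
Reactants: 5 4-(benzyloxy)-8-methoxynaphthalene-1-carbaldehyde
Product: 6 (2E)-3-[4-(benzyloxy)-8-methoxynaphthalen-1-yl]prop-2-enal
Conditions: Ph3P=CHCHO, toluene, 100 °C
Reagents that add atoms: (triphenylphosphoranylidene)acetaldehyde O=CC=P(c1ccccc1)(c1ccccc1)c1ccccc1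
Why: Wittig reaction of a stabilised formyl ylide with a non-enolisable aromatic aldehyde, which adds C3 and C2 and gives the (E)-enal.

Step 5
Reactants: 6 (2E)-3-[4-(benzyloxy)-8-methoxynaphthalen-1-yl]prop-2-enal; 7 potassium furan-2-yltrifluoroborate
Product: 8 (3R)-3-[4-(benzyloxy)-8-methoxynaphthalen-1-yl]-3-(furan-2-yl)propanal
Conditions: (2R,5R)-5-benzyl-2-tert-butyl-3-methylimidazolidin-4-one·HCl (20 mol %), HF (48% aq, 1 equiv), DME, −20 °C → rt
Reagents that add atoms: potassium furan-2-yltrifluoroborate (compound 7) [K+].F[B-](F)(F)c1ccco1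
Why: Iminium-catalysed Friedel–Crafts-type conjugate addition of a heteroaryl trifluoroborate: the (E)-iminium ion of 6 is screened on one face by the benzyl and tert-butyl groups of the catalyst, the borate-activated furan attacks C4 from the open face and HF takes up the BF3 as insoluble KBF4, so that C4 is set as (R) under catalyst control.

Step 6
Reactants: 8 (3R)-3-[4-(benzyloxy)-8-methoxynaphthalen-1-yl]-3-(furan-2-yl)propanal
Product: 10 (4R)-4-[4-(benzyloxy)-8-methoxynaphthalen-1-yl]-4-(furan-2-yl)butanal, via enol ether 9 (not isolated)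
Conditions: MeOCH2PPh3Cl, KOtBu, THF, 0 °C; then 1 M HCl, THF, rt
Reagents that add atoms: (methoxymethyl)triphenylphosphonium chloride [Cl-].COC[P+](c1ccccc1)(c1ccccc1)c1ccccc1 (C1); water O (aldehyde oxygen)
Why: Wittig methoxymethylenation and mild hydrolysis of the enol ether, the standard one-carbon aldehyde homologation, add C1, and C4 is safe because it is never alpha to a carbonyl group.

Step 7
Reactants: 10 (4R)-4-[4-(benzyloxy)-8-methoxynaphthalen-1-yl]-4-(furan-2-yl)butanal; 11 ethynylmagnesium bromide
Product: 12 (6R)-6-[4-(benzyloxy)-8-methoxynaphthalen-1-yl]-6-(furan-2-yl)hex-1-yn-3-ol (both C3 epimers)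
Conditions: HC≡CMgBr, THF, 0 °C; then aq NH4Cl
Reagents that add atoms: ethynylmagnesium bromide (compound 11) C#C[Mg]Br
Why: 1,2-Addition of an alkynyl Grignard reagent to an aldehyde adds C8a and C8; the carbinol centre forms without control, which is of no consequence because step 9 removes it.

Step 8
Reactants: 12 (6R)-6-[4-(benzyloxy)-8-methoxynaphthalen-1-yl]-6-(furan-2-yl)hex-1-yn-3-ol
Product: 14 (6R)-6-[4-(benzyloxy)-8-methoxynaphthalen-1-yl]-1-bromo-6-(furan-2-yl)hex-1-yn-3-ol (both C3 epimers), via dilithio derivative 13 (not isolated)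
Conditions: n-BuLi (2.0 equiv), THF, −78 °C; then BrCl2CCCl2Br (1.0 equiv), −78 → −30 °C; aq NH4Cl
Reagents that add atoms: 1,2-dibromo-1,1,2,2-tetrachloroethane BrC(Cl)(Cl)C(Cl)(Cl)Br
Why: Bromination of a lithium acetylide by halophilic attack on a polyhaloalkane, which hands bromine only to the carbanion, whereas the usual NBS/AgNO3 protocol would also brominate or oxidise the furan and the dialkoxynaphthalene.

Step 9
Reactants: 14 (6R)-6-[4-(benzyloxy)-8-methoxynaphthalen-1-yl]-1-bromo-6-(furan-2-yl)hex-1-yn-3-ol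
Product: 15 (6R)-6-[4-(benzyloxy)-8-methoxynaphthalen-1-yl]-1-bromo-6-(furan-2-yl)hex-1-yn-3-one
Conditions: Dess–Martin periodinane, CH2Cl2, 0 °C → rt
Reagents that add atoms: none
Why: Dess–Martin oxidation of a secondary propargylic alcohol works under near-neutral conditions that leave the furan, the bromoalkyne and the aryl ethers alone.

Step 10
Reactants: 15 (6R)-6-[4-(benzyloxy)-8-methoxynaphthalen-1-yl]-1-bromo-6-(furan-2-yl)hex-1-yn-3-one
Product: 17 (4R)-4-[4-(benzyloxy)-8-methoxynaphthalen-1-yl]-8-bromo-7-hydroxy-3,4-dihydronaphthalen-1(2H)-one, via oxa-bridged cycloadduct 16 (not isolated)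
Conditions: Me2AlCl (1.2 equiv), CH2Cl2, −78 → 0 °C; then 1 M HCl
Reagents that add atoms: none
Why: Me2AlCl binds the C1 carbonyl oxygen and lowers the LUMO of the bromoalkyne, so that the furan diene (C4a, C5, C6, C7) adds across C8a≡C8 in a concerted, asynchronous intramolecular [4+2] cycloaddition that forms C4a–C8a and C7–C8 and gives the 7-oxanorbornadiene 16. The closest known reactions are the alkylaluminium chloride-promoted intramolecular Diels–Alder reactions of 2-alkylfurans with enones and ynones held by a four-atom chain and the bimolecular additions of 3-bromopropiolates to 2-alkylfurans. Ring B closes as the six-membered carbocycle spanned by the tether C4–C3–C2–C1 with the carbonyl inside the new ring, and ring A closes as the cyclohexadiene half of the bicycle, which turns benzenoid when the Lewis acid ionises C4a–O to a cation spread over C4a, C6 and C8 and C7–H is lost, leaving the furan oxygen as the C7 phenoxide. No lasting stereocentre is made, since the bridgeheads C4a and C7 arise as a mixture relative to C4 and both end up sp2, while C4 keeps its hydrogen and its configuration. Regioselectivity is needed twice: the tether allows only the C4a–C8a/C7–C8 pairing, which is also the innate one because the bromine-bearing beta carbon meets the free furan alpha carbon, and the bridge can open productively only at C4a, which gives a tertiary cation with the acyl group on a nodal atom, whereas C4a has no hydrogen to lose after the opposite cleavage. Me2AlCl also destroys adventitious HCl as methane, which protects the furan, and the naphthalene cannot reach the alkyne in any unstrained geometry.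

Step 11
Reactants: 17 (4R)-4-[4-(benzyloxy)-8-methoxynaphthalen-1-yl]-8-bromo-7-hydroxy-3,4-dihydronaphthalen-1(2H)-one
Product: 18 (4R)-7-(benzyloxy)-4-[4-(benzyloxy)-8-methoxynaphthalen-1-yl]-8-bromo-3,4-dihydronaphthalen-1(2H)-one
Conditions: BnBr, K2CO3, DMF, rt
Reagents that add atoms: benzyl bromide BrCc1ccccc1
Why: Williamson ether synthesis at room temperature with a carbonate base, which deprotonates only the phenol and is too weak to touch C4–H, masks the C7 oxygen for the palladium step.

Step 12
Reactants: 18 (4R)-7-(benzyloxy)-4-[4-(benzyloxy)-8-methoxynaphthalen-1-yl]-8-bromo-3,4-dihydronaphthalen-1(2H)-one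
Product: 20 (4R)-7-(benzyloxy)-4-[4-(benzyloxy)-8-methoxynaphthalen-1-yl]-8-hydroxy-3,4-dihydronaphthalen-1(2H)-one, via pinacol boronate 19 (not isolated)
Conditions: B2pin2, KOAc, Pd(dppf)Cl2 (5 mol %), 1,4-dioxane, 90 °C; then NaBO3·4H2O, THF–H2O, rt
Reagents that add atoms: bis(pinacolato)diboron CC1(C)OB(OC1(C)C)B1OC(C)(C)C(C)(C)O1 (boron group of 19); sodium perborate [Na+].[Na+].O[B-]1(O)OO[B-](O)(O)OO1 (C8 oxygen)
Why: Miyaura borylation followed by ipso-oxidation of the aryl boronate turns C8–Br into C8–OH with acetate and perborate as the only bases, so that the base-induced racemisation known for 4-aryl-1-tetralones, a real danger in hot hydroxide under copper catalysis, is avoided.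

Step 13
Reactants: 20 (4R)-7-(benzyloxy)-4-[4-(benzyloxy)-8-methoxynaphthalen-1-yl]-8-hydroxy-3,4-dihydronaphthalen-1(2H)-one
Product: 21 (4R)-7,8-dihydroxy-4-(4-hydroxy-8-methoxynaphthalen-1-yl)-3,4-dihydronaphthalen-1(2H)-one
Conditions: H2 (1 atm), 10% Pd/C, EtOAc–MeOH, rt
Reagents that add atoms: none
Why: Catalytic hydrogenolysis cleaves both aryl benzyl ethers at atmospheric pressure faster than it attacks the hydrogen-bonded, electron-rich aryl ketone, and no base or acid is present that could affect C4.

Compound list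
1 | 1,5-dimethoxynaphthalene | COc1cccc2c(OC)cccc12 | starting material
2 | N-[(4,8-dimethoxynaphthalen-1-yl)methylidene]-N-methylmethanaminium dichlorophosphate | COc1cccc2c(OC)ccc(C=[N+](C)C)c12.[O-]P(=O)(Cl)Cl | intermediate
3 | 4,8-dimethoxynaphthalene-1-carbaldehyde | COc1cccc2c(OC)ccc(C=O)c12 | intermediate
4 | 4-hydroxy-8-methoxynaphthalene-1-carbaldehyde | COc1cccc2c(O)ccc(C=O)c12 | intermediate
5 | 4-(benzyloxy)-8-methoxynaphthalene-1-carbaldehyde | COc1cccc2c(OCc3ccccc3)ccc(C=O)c12 | intermediate
6 | (2E)-3-[4-(benzyloxy)-8-methoxynaphthalen-1-yl]prop-2-enal | COc1cccc2c(OCc3ccccc3)ccc(/C=C/C=O)c12 | intermediate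
7 | potassium furan-2-yltrifluoroborate | [K+].F[B-](F)(F)c1ccco1 | starting material
8 | (3R)-3-[4-(benzyloxy)-8-methoxynaphthalen-1-yl]-3-(furan-2-yl)propanal | COc1cccc2c(OCc3ccccc3)ccc([C@@H](CC=O)c3ccco3)c12 | intermediate
9 | 2-{(1R)-1-[4-(benzyloxy)-8-methoxynaphthalen-1-yl]-4-methoxybut-3-en-1-yl}furan (E/Z mixture) | COc1cccc2c(OCc3ccccc3)ccc([C@@H](CC=COC)c3ccco3)c12 | intermediate
10 | (4R)-4-[4-(benzyloxy)-8-methoxynaphthalen-1-yl]-4-(furan-2-yl)butanal | COc1cccc2c(OCc3ccccc3)ccc([C@@H](CCC=O)c3ccco3)c12 | intermediate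
11 | ethynylmagnesium bromide | C#C[Mg]Br | starting material
12 | (6R)-6-[4-(benzyloxy)-8-methoxynaphthalen-1-yl]-6-(furan-2-yl)hex-1-yn-3-ol (both C3 epimers) | COc1cccc2c(OCc3ccccc3)ccc([C@@H](CCC(O)C#C)c3ccco3)c12 | intermediate
13 | dilithium salt of 12 (lithium alkoxide and lithium acetylide) | [Li+].[Li+].COc1cccc2c(OCc3ccccc3)ccc([C@@H](CCC([O-])C#[C-])c3ccco3)c12 | intermediate
14 | (6R)-6-[4-(benzyloxy)-8-methoxynaphthalen-1-yl]-1-bromo-6-(furan-2-yl)hex-1-yn-3-ol (both C3 epimers) | COc1cccc2c(OCc3ccccc3)ccc([C@@H](CCC(O)C#CBr)c3ccco3)c12 | intermediate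
15 | (6R)-6-[4-(benzyloxy)-8-methoxynaphthalen-1-yl]-1-bromo-6-(furan-2-yl)hex-1-yn-3-one | COc1cccc2c(OCc3ccccc3)ccc([C@@H](CCC(=O)C#CBr)c3ccco3)c12 | intermediate
16 | 4-[4-(benzyloxy)-8-methoxynaphthalen-1-yl]-8-bromo-4a,7-epoxy-3,4,4a,7-tetrahydronaphthalen-1(2H)-one (C4 as in 15; bridgeheads C4a and C7 as a mixture) | COc1cccc2c(OCc3ccccc3)ccc([C@H]3CCC(=O)C4=C(Br)C5C=CC34O5)c12 | intermediate
17 | (4R)-4-[4-(benzyloxy)-8-methoxynaphthalen-1-yl]-8-bromo-7-hydroxy-3,4-dihydronaphthalen-1(2H)-one | COc1cccc2c(OCc3ccccc3)ccc([C@H]3CCC(=O)c4c3ccc(O)c4Br)c12 | intermediate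
18 | (4R)-7-(benzyloxy)-4-[4-(benzyloxy)-8-methoxynaphthalen-1-yl]-8-bromo-3,4-dihydronaphthalen-1(2H)-one | COc1cccc2c(OCc3ccccc3)ccc([C@H]3CCC(=O)c4c3ccc(OCc3ccccc3)c4Br)c12 | intermediate
19 | (4R)-7-(benzyloxy)-4-[4-(benzyloxy)-8-methoxynaphthalen-1-yl]-8-(4,4,5,5-tetramethyl-1,3,2-dioxaborolan-2-yl)-3,4-dihydronaphthalen-1(2H)-one | COc1cccc2c(OCc3ccccc3)ccc([C@H]3CCC(=O)c4c3ccc(OCc3ccccc3)c4B3OC(C)(C)C(C)(C)O3)c12 | intermediate
20 | (4R)-7-(benzyloxy)-4-[4-(benzyloxy)-8-methoxynaphthalen-1-yl]-8-hydroxy-3,4-dihydronaphthalen-1(2H)-one | COc1cccc2c(OCc3ccccc3)ccc([C@H]3CCC(=O)c4c3ccc(OCc3ccccc3)c4O)c12 | intermediate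
21 | (4R)-7,8-dihydroxy-4-(4-hydroxy-8-methoxynaphthalen-1-yl)-3,4-dihydronaphthalen-1(2H)-one | COc1cccc2c(O)ccc([C@H]3CCC(=O)c4c3ccc(O)c4O)c12 | target

Total step count: 13. Longest linear sequence: 13 steps (1 → 21); 7 and 11 are purchased.

Steps most likely to fail

**Step 10.**
- The activated triple bond may take up chloride or methyl from aluminium, or the furan may break down, before the two ends of the hindered chain meet. The bulky peri-substituted aryl group on the tether may also disfavour the folded conformer.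
- Heating in toluene and opening the bridge afterwards with a catalytic acid would be tried first.
- The change of approach builds ring A bimolecularly and closes ring B afterwards. It sets out from aldehyde 10 and comes back at 18.
- Pinnick oxidation (NaClO2, NaH2PO4, 2-methyl-2-butene) should give the butanoic acid F1, and MeI/K2CO3 its methyl ester F2.
- Methyl 3-bromopropiolate F3 (from methyl propiolate, NBS, cat. AgNO3) should add to the furan of F2 in warm toluene. The established orientation puts the ester-bearing carbon on the substituted furan carbon and gives the oxa-bridged diester F4.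
- BF3·OEt2 should open F4 to the bromophenol benzoate F5, and BnBr/K2CO3 should give the benzyl ether F6.
- A Dieckmann condensation under soft enolisation (TiCl4, Bu3N, CH2Cl2, chosen to spare C4–H) forms C1–C2 and gives the β-keto ester F7.
- Krapcho demethoxycarbonylation (LiCl, wet DMSO, heat) then leads to 18.

**Step 5.**
- Iminium formation and attack on the electron-rich, peri-hindered enal may be slow.
- Protodeboronation of the trifluoroborate could then take over, and a sluggish reaction could erode the facial selectivity.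
- The fallback replaces catalyst-controlled C–C formation by a stereospecific boron-to-carbon migration. It sets out from aldehyde 5 and comes back at aldehyde 8.
- Horner–Wadsworth–Emmons reaction with tert-butyl diethylphosphonoacetate (NaH, THF) should give the (E)-acrylate F8.
- Copper-catalysed asymmetric β-borylation (CuCl, NaOtBu, a Josiphos-type ferrocenyl diphosphine of the appropriate hand, B2pin2, MeOH, THF) should give the (R)-β-boryl ester F9.
- 2-Furyllithium F10 (furan, n-BuLi) adds to boron at −78 °C to give the lithium boronate F11.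
- One equivalent of NBS at −78 °C triggers 1,2-migration of the benzylic carbon with retention and loss of the boron group, giving the tert-butyl ester F12.
- i-Bu2AlH in toluene at −78 °C then gives 8.

**Step 12.**
- Oxidative addition and boryl transfer at a bromide flanked on both sides may be slow, and protodebromination may compete.
- The fallback uses halogen–metal exchange at the alcohol oxidation level. It sets out from 18 and comes back at 20.
- NaBH4 in MeOH should reduce the ketone to the bromotetralol F13, which also removes the acidity of C4–H.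
- n-BuLi (2 equiv, THF, −78 °C) forms the alkoxide and exchanges bromine for lithium, and B(OMe)3 traps the aryllithium as the cyclic boronate F14.
- H2O2/NaOH oxidises F14 in the same flask to the hydroxytetralol F15.
- MnO2 in CH2Cl2 takes the benzylic alcohol back to the ketone 20.

Further compounds
F1 | step 10 | (4R)-4-[4-(benzyloxy)-8-methoxynaphthalen-1-yl]-4-(furan-2-yl)butanoic acid | COc1cccc2c(OCc3ccccc3)ccc([C@@H](CCC(=O)O)c3ccco3)c12
F2 | step 10 | methyl (4R)-4-[4-(benzyloxy)-8-methoxynaphthalen-1-yl]-4-(furan-2-yl)butanoate | COc1cccc2c(OCc3ccccc3)ccc([C@@H](CCC(=O)OC)c3ccco3)c12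
F3 | step 10 | methyl 3-bromopropiolate | COC(=O)C#CBr
F4 | step 10 | methyl 3-bromo-1-{1-[4-(benzyloxy)-8-methoxynaphthalen-1-yl]-4-methoxy-4-oxobutyl}-7-oxabicyclo[2.2.1]hepta-2,5-diene-2-carboxylate (side-chain centre as in 10; bridgeheads as a mixture) | COc1cccc2c(OCc3ccccc3)ccc([C@@H](CCC(=O)OC)C34OC(C=C3)C(Br)=C4C(=O)OC)c12
F5 | step 10 | methyl 2-bromo-3-hydroxy-6-{1-[4-(benzyloxy)-8-methoxynaphthalen-1-yl]-4-methoxy-4-oxobutyl}benzoate (centre as in 10) | COc1cccc2c(OCc3ccccc3)ccc([C@@H](CCC(=O)OC)c3ccc(O)c(Br)c3C(=O)OC)c12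
F6 | step 10 | methyl 3-(benzyloxy)-2-bromo-6-{1-[4-(benzyloxy)-8-methoxynaphthalen-1-yl]-4-methoxy-4-oxobutyl}benzoate (centre as in 10) | COc1cccc2c(OCc3ccccc3)ccc([C@@H](CCC(=O)OC)c3ccc(OCc4ccccc4)c(Br)c3C(=O)OC)c12
F7 | step 10 | methyl 7-(benzyloxy)-4-[4-(benzyloxy)-8-methoxynaphthalen-1-yl]-8-bromo-1-oxo-1,2,3,4-tetrahydronaphthalene-2-carboxylate (C4 as in 18; C2 enolisable) | COc1cccc2c(OCc3ccccc3)ccc([C@H]3CC(C(=O)OC)C(=O)c4c3ccc(OCc3ccccc3)c4Br)c12
F8 | step 5 | tert-butyl (2E)-3-[4-(benzyloxy)-8-methoxynaphthalen-1-yl]prop-2-enoate | COc1cccc2c(OCc3ccccc3)ccc(/C=C/C(=O)OC(C)(C)C)c12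
F9 | step 5 | tert-butyl (3R)-3-[4-(benzyloxy)-8-methoxynaphthalen-1-yl]-3-(4,4,5,5-tetramethyl-1,3,2-dioxaborolan-2-yl)propanoate | COc1cccc2c(OCc3ccccc3)ccc([C@@H](CC(=O)OC(C)(C)C)B3OC(C)(C)C(C)(C)O3)c12
F10 | step 5 | 2-furyllithium | [Li]c1ccco1
F11 | step 5 | lithium furan-2-yl boronate complex of F9 | [Li+].COc1cccc2c(OCc3ccccc3)ccc([C@@H](CC(=O)OC(C)(C)C)[B-]3(c4ccco4)OC(C)(C)C(C)(C)O3)c12
F12 | step 5 | tert-butyl (3R)-3-[4-(benzyloxy)-8-methoxynaphthalen-1-yl]-3-(furan-2-yl)propanoate | COc1cccc2c(OCc3ccccc3)ccc([C@@H](CC(=O)OC(C)(C)C)c3ccco3)c12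
F13 | step 12 | 7-(benzyloxy)-4-[4-(benzyloxy)-8-methoxynaphthalen-1-yl]-8-bromo-1,2,3,4-tetrahydronaphthalen-1-ol (C4 as in 18; both C1 epimers) | COc1cccc2c(OCc3ccccc3)ccc([C@H]3CCC(O)c4c3ccc(OCc3ccccc3)c4Br)c12
F14 | step 12 | cyclic C8 boronic acid C1 hemiester (oxaborole) of the tetralol (C4 as in 18) | COc1cccc2c(OCc3ccccc3)ccc([C@H]3CCC4OB(O)c5c(OCc6ccccc6)ccc3c45)c12
F15 | step 12 | 7-(benzyloxy)-4-[4-(benzyloxy)-8-methoxynaphthalen-1-yl]-1,2,3,4-tetrahydronaphthalene-1,8-diol (C4 as in 18; both C1 epimers) | COc1cccc2c(OCc3ccccc3)ccc([C@H]3CCC(O)c4c3ccc(OCc3ccccc3)c4O)c12
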